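The earlier runs and the new flask were generated by integration with made-up constants; scatter was added.

Fraction of the charge per minute is the unit I reckon in, as with a velocity read off a progress curve. In these flasks, starting material turns into target and a little side product while solid reagent dissolves, with some protic impurity present.

| flask | starting material | solid reagent | protic impurity | remark | time |
|---|---|---|---|---|---|
| ochre | 0.44 M | 1.1 equiv | 10 mM | run made earlier |  |
| green | 0.44 M | 1.1 equiv | 15 mM | run made earlier |  |
| Saturday's | 0.44 M | 1.10 equiv | 8.80 mM |  | 2.5 h |
| Friday's | 0.44 M | 1.10 equiv | 13.0 mM |  | 2.5 h |

| run | time / min | target / % | side product / % | starting material / % |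
|---|---|---|---|---|
| ochre | 12.0 | 0.7 | 0 | 97.2 |
| ochre | 40.0 | 9.7 | 0 | 89.8 |
| ochre | 60.0 | 14.8 | 0.3 | 82.9 |
| ochre | 120 | 30.6 | 0.9 | 66.6 |
| green | 8.00 | 2.1 | 0.6 | 97.0 |
| green | 20.0 | 2.2 | 0 | 94.0 |
| green | 50.0 | 11.1 | 0.6 | 86.1 |
| green | 120 | 30.2 | 2.6 | 64.2 |

(readings scatter by 1 percentage point)

- which of these there is most of at the end, counted by the starting material in it, Saturday's (side product / target / starting material)
- which of these there is most of at the end, counted by the starting material in it, Friday's (side product / target / starting material)
- how much there is at the end of the one of these that leads, in percent of the starting material charged: Saturday's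
- how much there is at the end of the one of these that leads, in percent of the starting material charged: Friday's

- given per volume of solution although it is solid: solid reagent
- the numbers in the tables scatter by 1 percentage point (one standard deviation)
- at the start none of the solid reagent is in solution

I replace each curve by its mean fall, the loss of starting material between the second and last readings divided by the time between them. Ochre gives 0.00290 /min and green 0.00298 /min, so I carry their mean, the mean fall 0.00294 /min, an apparent zero order.

What error does the straight line make? Reading down the tables, it puts ochre's third reading at 84.0% against 82.9%, and green's at 85.1% against 86.1%. Both misses are about the scatter of 1 percentage point.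

The last rows read 66.6% and 64.2% at 120 min. With that scatter, I build no effect of [protic impurity] on the gap. I average them and extend the line to 2.5 h, which gives 56.6% for both new flasks. Even if all the loss were target, that would be 43.4%, less than what remains.

The forecast also names starting material for both flasks, with 58% for Saturday's and 57% for Friday's, a split I don't make: “Starting material therefore still leads in both runs”.

The flasks give starting material at 57.1% in Saturday's and starting material at 56.4% in Friday's.

    starting material + coupling partner ⇌ target (K = 10.9 /M, k = 0.00102 /M/s)
    starting material + 2 coupling partner → side product (k = 8.91 × 10⁻⁴ /M²/s)
    solid reagent ⇌ coupling partner, rate k3*(cs3 - [coupling partner]) while solid is left; crystals form when [coupling partner] > cs3 (solubility = 0.390 M, k = 1.12 × 10⁻⁴ /s)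
    starting material + protic impurity → quenched substrate (k = 0.0153 /M/s)

In Saturday's, starting material falls from 79.0% to 57.1% over the second half of the time, a mean of 0.00291 /min against my 0.00294 /min, and at the end 34.7% of the charged solid reagent is still there. The neighbour is that flask left until 10 h. The same line, carried there, gives an impossible −75.7%. That neighbour holds 0% of its solid reagent and 33.1% starting material, and its target, at 45.3%, stands higher.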